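**Retrosynthetic overview**
1. Numbering: ring A has C1 (OH), C2 (bridging O), C3–C5 (Br) and C6 (H); ring B has C1' (bridging O), C3' and C5' (Br) and C6' (OH).
2. The strategy rests on the bridging oxygen at ring-A C2, wedged between C1–O and C3–Br. It is too hindered and too weakly nucleophilic to arylate, so it is alkylated at the sp3 CH2Cl of methyl 4-chloroacetoacetate.
3. Ring B is then grown around that oxygen. C1', C6' and C5' come from the acetoacetate chain, used as its 1,3-bis(silyl enol ether), and C2'–C4' come from 1,1,3,3-tetramethoxypropane. A formal [3+3] cyclocondensation forms C1'–C2' and C4'–C5' and gives a 3-aryloxysalicylate.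
4. End game: saponification, then bromine (bromination at C3' para to OH, ipso bromodecarboxylation at C5'), then BBr3 cleavage of the C1 methyl ether.
5. Ring order: ring A is bought as guaiacol and tribrominated first; ring B is the only ring that is constructed (step 5).

Key step: step 5

Remark: the target has no stereocentre and its diaryl ether axis rotates freely, so it is achiral and no stereocontrol is needed.

**Step 1**
Reactants: 1 guaiacol (2-methoxyphenol)
Product: 2 2,3,4-tribromo-6-methoxyphenol (4,5,6-tribromoguaiacol)
Conditions: Br2 (3.05 equiv), AcOH, 15 → 25 °C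
Reagents that add atoms: bromine, BrBr
Why: Electrophilic aromatic bromination in which the free hydroxyl directs to its para and ortho positions and the methoxy group to its para position, while the last C–H (meta to OH, in a ring then carrying three bromines) is too deactivated to react, so the reaction should stop at the 4,5,6-tribromide.

**Step 2**
Reactants: 2 2,3,4-tribromo-6-methoxyphenol; 3 methyl 4-chloroacetoacetate
Product: 4 methyl 4-(2,3,4-tribromo-6-methoxyphenoxy)-3-oxobutanoate
Conditions: K2CO3 (1.5 equiv), acetone, reflux, slow addition of 3 (1.1 equiv)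
Reagents that add atoms: none
Why: Williamson ether synthesis (SN2) at the primary α-chloro ketone carbon, an sp3 electrophile activated by the adjacent carbonyl that should accept even this di-ortho-substituted, weakly basic phenoxide, which is itself too weak a base to promote much self-condensation of the chloro keto ester.

**Step 3**
Reactants: 4 methyl 4-(2,3,4-tribromo-6-methoxyphenoxy)-3-oxobutanoate
Product: 5 methyl 3-(trimethylsilyloxy)-4-(2,3,4-tribromo-6-methoxyphenoxy)but-2-enoate (geometric mixture)
Conditions: Me3SiCl (1.5 equiv), Et3N (1.6 equiv), toluene, 20 °C, 48 h; filtered under Ar, used crude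
Reagents that add atoms: chlorotrimethylsilane, C[Si](C)(C)Cl
Why: Silyl enol ether formation by O-silylation of the conjugated enol of the β-keto ester under amine conditions, the first stage of the standard two-stage preparation of 1,3-bis(silyl enol ethers).

**Step 4**
Reactants: 5 methyl 3-(trimethylsilyloxy)-4-(2,3,4-tribromo-6-methoxyphenoxy)but-2-enoate
Product: 7 1-methoxy-1,3-bis(trimethylsilyloxy)-4-(2,3,4-tribromo-6-methoxyphenoxy)buta-1,3-diene (geometric mixture), via lithium dienolate 6 (not isolated)
Conditions: LDA (1.02 equiv) added slowly to 5, THF, −78 °C, 45 min; Me3SiCl (1.3 equiv), −78 → 20 °C; pentane, filtered under Ar, used crude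
Reagents that add atoms: chlorotrimethylsilane, C[Si](C)(C)Cl
Why: γ-Deprotonation of the 3-silyloxy enoate (vinylogous ester enolate formation) should be much faster at −78 °C than metalation of the single ring-A C–H or attack on the aryl bromides, provided the amide base is never in excess, and O-silylation of the dienolate then gives the 1,3-bis(silyl enol ether).

**Step 5**
Reactants: 7 1-methoxy-1,3-bis(trimethylsilyloxy)-4-(2,3,4-tribromo-6-methoxyphenoxy)buta-1,3-diene; 8 1,1,3,3-tetramethoxypropane
Product: 10 methyl 2-hydroxy-3-(2,3,4-tribromo-6-methoxyphenoxy)benzoate, via open-chain acetal adduct 9 (not isolated)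
Conditions: 8 (1.1 equiv), Me3SiOTf (0.2 equiv), CH2Cl2, −78 → 20 °C, 16 h; then 10% aq. HCl
Reagents that add atoms: none
Why: The silyl triflate ionises one acetal of 8 to an oxocarbenium ion, which is attacked by the terminal, aryloxy-bearing carbon of diene 7 in a vinylogous Mukaiyama-type addition (bond C1'–C2'), giving adduct 9 with loss of methoxytrimethylsilane. Ionisation of the second acetal and attack by the carbon between the ester and the silyloxy carbon (bond C4'–C5') closes ring B in a 6-(enolendo)-exo-trig mode. Two β-eliminations of methanol and tautomerisation then aromatise the ring to the salicylate, and the acid work-up completes elimination and desilylation. The closest known reaction type is the formal [3+3] cyclocondensation of 1,3-bis(silyl enol ethers) with malonaldehyde bis-acetals to give salicylates, which is known to tolerate 4-aryloxy substituents on the diene. No stereocentre remains, since the two in 9 are destroyed on aromatisation. The only selectivity needed is the order of bond formation, which is fixed by the higher nucleophilicity of the terminal diene carbon; the symmetric dielectrophile leaves no regiochemical choice and places the ester at C5', ortho to the new hydroxyl.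

**Step 6**
Reactants: 10 methyl 2-hydroxy-3-(2,3,4-tribromo-6-methoxyphenoxy)benzoate
Product: 11 2-hydroxy-3-(2,3,4-tribromo-6-methoxyphenoxy)benzoic acid
Conditions: NaOH (4 equiv), MeOH–H2O (3:1), 65 °C; then 2 M HCl
Reagents that add atoms: sodium hydroxide, [Na+].[OH-]
Why: Saponification (base-mediated acyl substitution of the methyl ester), to which the diaryl ether and the unactivated aryl bromides are inert, with acidification returning the salicylic acid.

**Step 7**
Reactants: 11 2-hydroxy-3-(2,3,4-tribromo-6-methoxyphenoxy)benzoic acid
Product: 13 2,4-dibromo-6-(2,3,4-tribromo-6-methoxyphenoxy)phenol, via 5-bromosalicylic acid 12 (not isolated)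
Conditions: Br2 (2.15 equiv), AcOH–H2O (4:1), 20 → 45 °C
Reagents that add atoms: bromine, BrBr
Why: Electrophilic aromatic bromination para to the free phenol (C3') followed by ipso bromodecarboxylation ortho to it (C5'), the classical behaviour of salicylic acids toward aqueous bromine; the other ortho position carries the aryloxy group, and ring A, tribrominated and without a free hydroxyl, is too deactivated to compete.

**Step 8**
Reactants: 13 2,4-dibromo-6-(2,3,4-tribromo-6-methoxyphenoxy)phenol
Product: 14 3,4,5-tribromo-2-(3,5-dibromo-2-hydroxyphenoxy)phenol (target)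
Conditions: BBr3 (3.5 equiv), CH2Cl2, −78 → 20 °C; then H2O, 0 °C
Reagents that add atoms: none
Why: Lewis acid-mediated aryl methyl ether cleavage (BBr3 demethylation, bromide attacking the O-methyl of the boron-complexed ether), which leaves diaryl ether C–O bonds and aryl bromides untouched, with hydrolysis of the aryl borates releasing both phenols.

**Compound list**
1 | guaiacol (2-methoxyphenol) | COc1ccccc1O | starting material
2 | 2,3,4-tribromo-6-methoxyphenol | COc1cc(Br)c(Br)c(Br)c1O | intermediate
3 | methyl 4-chloroacetoacetate | COC(=O)CC(=O)CCl | starting material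
4 | methyl 4-(2,3,4-tribromo-6-methoxyphenoxy)-3-oxobutanoate | COC(=O)CC(=O)COc1c(OC)cc(Br)c(Br)c1Br | intermediate
5 | methyl 3-(trimethylsilyloxy)-4-(2,3,4-tribromo-6-methoxyphenoxy)but-2-enoate (geometric mixture) | COC(=O)C=C(O[Si](C)(C)C)COc1c(OC)cc(Br)c(Br)c1Br | intermediate
6 | lithium 1-methoxy-3-(trimethylsilyloxy)-4-(2,3,4-tribromo-6-methoxyphenoxy)buta-1,3-dien-1-olate (not isolated) | [Li]OC(OC)=CC(O[Si](C)(C)C)=COc1c(OC)cc(Br)c(Br)c1Br | intermediate
7 | 1-methoxy-1,3-bis(trimethylsilyloxy)-4-(2,3,4-tribromo-6-methoxyphenoxy)buta-1,3-diene (geometric mixture) | COC(O[Si](C)(C)C)=CC(O[Si](C)(C)C)=COc1c(OC)cc(Br)c(Br)c1Br | intermediate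
8 | 1,1,3,3-tetramethoxypropane | COC(OC)CC(OC)OC | starting material
9 | methyl 5,7,7-trimethoxy-3-(trimethylsilyloxy)-4-(2,3,4-tribromo-6-methoxyphenoxy)hept-2-enoate (diastereomer mixture, not isolated) | COC(=O)C=C(O[Si](C)(C)C)C(Oc1c(OC)cc(Br)c(Br)c1Br)C(OC)CC(OC)OC | intermediate
10 | methyl 2-hydroxy-3-(2,3,4-tribromo-6-methoxyphenoxy)benzoate | COC(=O)c1cccc(Oc2c(OC)cc(Br)c(Br)c2Br)c1O | intermediate
11 | 2-hydroxy-3-(2,3,4-tribromo-6-methoxyphenoxy)benzoic acid | OC(=O)c1cccc(Oc2c(OC)cc(Br)c(Br)c2Br)c1O | intermediate
12 | 5-bromo-2-hydroxy-3-(2,3,4-tribromo-6-methoxyphenoxy)benzoic acid (not isolated) | OC(=O)c1cc(Br)cc(Oc2c(OC)cc(Br)c(Br)c2Br)c1O | intermediate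
13 | 2,4-dibromo-6-(2,3,4-tribromo-6-methoxyphenoxy)phenol | COc1cc(Br)c(Br)c(Br)c1Oc1cc(Br)cc(Br)c1O | intermediate
14 | 3,4,5-tribromo-2-(3,5-dibromo-2-hydroxyphenoxy)phenol | Oc1cc(Br)c(Br)c(Br)c1Oc1cc(Br)cc(Br)c1O | target

**Totals**
Total step count: 8. Longest linear sequence: 8 steps (from guaiacol).

**Steps most likely to fail**

Step 5 (key cyclocondensation). The addition may stop at open-chain or partly eliminated stages, or protodesilylation of the diene back to the keto ester may outrun C–C bond formation. Fallback, setting out from 2 and returning at 10: the phenoxide of 2 would be arylated by nucleophilic aromatic substitution on methyl 3-fluoro-2-nitrobenzoate (K2CO3, DMSO, 90 °C), where the ortho nitro group activates fluoride displacement enough for a hindered phenoxide, to give methyl 2-nitro-3-(2,3,4-tribromo-6-methoxyphenoxy)benzoate F1. Reduction of the nitro group with iron and ammonium chloride (aq. EtOH, 75 °C), which spares aryl bromides, would give methyl 2-amino-3-(2,3,4-tribromo-6-methoxyphenoxy)benzoate F2. Diazotisation (NaNO2, aq. H2SO4–AcOH, 0 °C) would give 2-(methoxycarbonyl)-6-(2,3,4-tribromo-6-methoxyphenoxy)benzenediazonium hydrogensulfate F3, and its hydrolysis in hot dilute sulfuric acid would give salicylate 10.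

Step 4 (second silylation). The amide base may metalate the ring-A C–H flanked by bromine and methoxy, leading to bromine migration or aryne formation, or the γ-deprotonation may be incomplete. Fallback, setting out from 4 and returning at 7: the amide base is abandoned in favour of soft enolisation. Keto ester 4 would be treated with Me3SiOTf (2.3 equiv) and Et3N (2.6 equiv) in Et2O at 0 → 20 °C, so that both silyl groups are installed by Lewis-acid-assisted enolisation in one operation. After separation of the ammonium triflate layer, diene 7 would be used crude.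

Step 2 (O-alkylation). Base-induced self-condensation and C-alkylation of the chloro keto ester may outpace O-alkylation by the sluggish phenoxide. Fallback, setting out from 2 and returning at 4: the phenol would be alkylated with methyl (E)-4-bromo-3-methoxybut-2-enoate (K2CO3, acetone, reflux), a masked 4-bromoacetoacetate with neither an acidic methylene nor a free ketone, to give methyl (E)-3-methoxy-4-(2,3,4-tribromo-6-methoxyphenoxy)but-2-enoate F4. Hydrolysis of the enol ether (2 M HCl, THF, 40 °C) would then give keto ester 4.

**Further compounds**
F1 | step 5 | methyl 2-nitro-3-(2,3,4-tribromo-6-methoxyphenoxy)benzoate | COC(=O)c1cccc(Oc2c(OC)cc(Br)c(Br)c2Br)c1[N+](=O)[O-]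
F2 | step 5 | methyl 2-amino-3-(2,3,4-tribromo-6-methoxyphenoxy)benzoate | COC(=O)c1cccc(Oc2c(OC)cc(Br)c(Br)c2Br)c1N
F3 | step 5 | 2-(methoxycarbonyl)-6-(2,3,4-tribromo-6-methoxyphenoxy)benzenediazonium hydrogensulfate | COC(=O)c1cccc(Oc2c(OC)cc(Br)c(Br)c2Br)c1[N+]#N.OS(=O)(=O)[O-]
F0 | step 4 | none | none
F4 | step 2 | methyl (E)-3-methoxy-4-(2,3,4-tribromo-6-methoxyphenoxy)but-2-enoate | COC(=O)/C=C(/OC)COc1c(OC)cc(Br)c(Br)c1Br
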